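**Retrosynthetic overview**

1. Target 24 ⇐ protected macrocycle 21, by removing the three aryl MOM ethers and then the C1 silyl ether without Brønsted acid at the benzylic carbinol.
2. 21 ⇐ open-chain bromide 19, by cutting the C14–ring A bond (B-alkyl Suzuki macrocyclization). The strategy rests on C14 sitting on a ring A carbon that is meta to both ring A oxygens (phenol O and diaryl ether O) and has only CH neighbours, so a bromide there is open to palladium and lies far from the crowded ring B ether carbon and from carbinol C1.
3. 19 ⇐ aryl ketone 17 (C1 set R by Noyori transfer hydrogenation) ⇐ Weinreb amide 8 + the C2–C14 (E)-dienyl Grignard reagent 15, made from oct-7-yn-1-ol and 5-bromopent-1-ene with Na/NH3 fixing the C8–C9 E-alkene.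
4. 8 ⇐ Ullmann coupling of gallate-derived phenol 4 with dibromide 6 (from 3,5-dibromophenol), which makes the hindered diaryl ether intermolecularly.
5. Ring order: rings A and B come with the starting materials; the only ring formed is the 22-membered macrocycle, closed in step 13.

Key step: step 13

Remark: C1 is the carbinol carbon on ring B, C8=C9 the alkene, C14 the benzylic carbon on ring A. The carbinol of the target SMILES is read as R (O > ring B carbon > C2 > H). The C13 chain is built from oct-7-yn-1-ol and 5-bromopent-1-ene because this needs no alcohol protection.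

**Route**

Step 1
Reactants: 1 methyl gallate
Product: 2 methyl 4-(benzyloxy)-3,5-dihydroxybenzoate
Conditions: BnBr (1.05 equiv), KHCO3, KI (cat.), DMF, 30 °C
Reagents that add atoms: benzyl bromide, BrCc1ccccc1
Why: Williamson etherification; the 4-OH para to the ester is the most acidic phenol, so the weak base should ionize and benzylate O-4 preferentially.

Step 2
Reactants: 2 methyl 4-(benzyloxy)-3,5-dihydroxybenzoate
Product: 3 methyl 4-(benzyloxy)-3,5-bis(methoxymethoxy)benzoate
Conditions: MOMCl (3 equiv), iPr2NEt, CH2Cl2, 0 °C → rt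
Reagents that add atoms: chloromethyl methyl ether, COCCl
Why: O-alkylation of the two remaining phenols with MOMCl and Hünig's base (acetal-forming Williamson etherification); ester and benzyl ether are inert.

Step 3
Reactants: 3 methyl 4-(benzyloxy)-3,5-bis(methoxymethoxy)benzoate
Product: 4 methyl 4-hydroxy-3,5-bis(methoxymethoxy)benzoate
Conditions: H2 (1 atm), Pd/C, EtOAc, rt
Reagents that add atoms: none
Why: Palladium-catalysed hydrogenolysis of the benzyl ether under neutral conditions should free only the 4-OH; MOM acetals and the ester are untouched and no halide is present yet.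

Step 4
Reactants: 5 3,5-dibromophenol
Product: 6 1,3-dibromo-5-(methoxymethoxy)benzene
Conditions: MOMCl, iPr2NEt, CH2Cl2, 0 °C → rt
Reagents that add atoms: chloromethyl methyl ether, COCCl
Why: MOM protection of the phenol by O-alkylation, giving a base-stable symmetric dibromide.

Step 5
Reactants: 4 methyl 4-hydroxy-3,5-bis(methoxymethoxy)benzoate; 6 1,3-dibromo-5-(methoxymethoxy)benzene (3 equiv)
Product: 7 methyl 4-[3-bromo-5-(methoxymethoxy)phenoxy]-3,5-bis(methoxymethoxy)benzoate
Conditions: CuI (10 mol%), picolinic acid (20 mol%), K3PO4, DMSO, 90 °C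
Reagents that add atoms: none
Why: Ullmann-type copper-catalysed diaryl ether synthesis; the picolinate ligand system accepts ortho,ortho-disubstituted phenoxides, and the excess of the symmetric dibromide should hold back double arylation while MOM ethers and the ester survive anhydrous phosphate.

Step 6
Reactants: 7 methyl 4-[3-bromo-5-(methoxymethoxy)phenoxy]-3,5-bis(methoxymethoxy)benzoate
Product: 8 4-[3-bromo-5-(methoxymethoxy)phenoxy]-N-methoxy-N-methyl-3,5-bis(methoxymethoxy)benzamide
Conditions: MeNH(OMe)·HCl, iPrMgCl, THF, −20 → 0 °C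
Reagents that add atoms: N,O-dimethylhydroxylamine hydrochloride, CNOC.Cl
Why: Weinreb amide formation by aminolysis of the ester with the magnesium amide made in the flask; iPrMgCl without LiCl should not exchange with the unactivated aryl bromide at this temperature.

Step 7
Reactants: 9 oct-7-yn-1-ol; 10 5-bromopent-1-ene
Product: 12 tridec-12-en-7-yn-1-ol, via dilithium alkoxide acetylide 11 (not isolated)
Conditions: n-BuLi (2.1 equiv), THF/DMPU, −78 → −20 °C; then 10, −20 °C → rt; then H2O
Reagents that add atoms: none
Why: C-alkylation of an alkynol dianion (acetylide SN2 on a primary bromide); the acetylide carbon is far more nucleophilic than the lithium alkoxide, so no hydroxyl protection is needed.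

Step 8
Reactants: 12 tridec-12-en-7-yn-1-ol
Product: 13 (E)-trideca-7,12-dien-1-ol
Conditions: Na, liq. NH3/THF, −33 °C; then NH4Cl
Reagents that add atoms: none
Why: Dissolving-metal reduction of an internal alkyne; the vinyl radical anion and vinyl anion adopt the trans arrangement before protonation by ammonia, giving the E-alkene, and the isolated terminal alkene is not reduced.

Step 9
Reactants: 13 (E)-trideca-7,12-dien-1-ol
Product: 14 (E)-13-bromotrideca-1,6-diene
Conditions: CBr4, PPh3, CH2Cl2, 0 °C
Reagents that add atoms: carbon tetrabromide, BrC(Br)(Br)Br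
Why: Appel bromination, an SN2 displacement of the oxyphosphonium at a primary carbon; both alkenes are inert.

Step 10
Reactants: 14 (E)-13-bromotrideca-1,6-diene; 8 4-[3-bromo-5-(methoxymethoxy)phenoxy]-N-methoxy-N-methyl-3,5-bis(methoxymethoxy)benzamide
Product: 17 (E)-1-{4-[3-bromo-5-(methoxymethoxy)phenoxy]-3,5-bis(methoxymethoxy)phenyl}tetradeca-8,13-dien-1-one, via Grignard reagent 15 (not isolated), via magnesium hemiaminal chelate 16 (not isolated)
Conditions: Mg, I2 (cat.), THF, rt → 40 °C; then 8, THF, 0 °C; then H2O
Reagents that add atoms: none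
Why: Grignard acylation of a Weinreb amide; the five-membered magnesium chelate 16 stops the addition at the ketone stage, and the aryl bromide and MOM ethers are inert to a primary alkylmagnesium bromide at 0 °C.

Step 11
Reactants: 17 (E)-1-{4-[3-bromo-5-(methoxymethoxy)phenoxy]-3,5-bis(methoxymethoxy)phenyl}tetradeca-8,13-dien-1-one
Product: 18 (R,E)-1-{4-[3-bromo-5-(methoxymethoxy)phenoxy]-3,5-bis(methoxymethoxy)phenyl}tetradeca-8,13-dien-1-ol
Conditions: RuCl(p-cymene)[(R,R)-TsDPEN] (2 mol%), HCO2H/Et3N (5:2), DMF, 30 °C
Reagents that add atoms: none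
Why: Noyori asymmetric transfer hydrogenation of an aryl alkyl ketone; the (R,R)-ligand, through the CH/π contact between ring B and the cymene ligand, should deliver hydride to the Si face and give the R carbinol (the sense known for acetophenone), while the outer-sphere hydride transfer leaves the isolated alkenes and the aryl bromide alone.

Step 12
Reactants: 18 (R,E)-1-{4-[3-bromo-5-(methoxymethoxy)phenoxy]-3,5-bis(methoxymethoxy)phenyl}tetradeca-8,13-dien-1-ol
Product: 19 tert-butyl{[(R,E)-1-{4-[3-bromo-5-(methoxymethoxy)phenoxy]-3,5-bis(methoxymethoxy)phenyl}tetradeca-8,13-dien-1-yl]oxy}dimethylsilane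
Conditions: TBSCl, imidazole, DMF, rt
Reagents that add atoms: tert-butyldimethylsilyl chloride, CC(C)(C)[Si](C)(C)Cl
Why: Silylation of the secondary benzylic alcohol under the imidazole/DMF protocol, which needs no silyl triflate that could attack the MOM acetals; configuration at C1 is not touched.

Step 13
Reactants: 19 tert-butyl{[(R,E)-1-{4-[3-bromo-5-(methoxymethoxy)phenoxy]-3,5-bis(methoxymethoxy)phenyl}tetradeca-8,13-dien-1-yl]oxy}dimethylsilane
Product: 21 (1R,8E)-1-O-TBS-tri-O-MOM derivative of the target (protected 22-membered macrocycle), via alkyl-9-BBN borane 20 (not isolated)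
Conditions: 9-BBN (1.3 equiv), THF, 0 °C → rt; then syringe-pump addition over 12 h to Pd(dppf)Cl2 (20 mol%), AsPh3 (20 mol%), Cs2CO3 (4 equiv), degassed DMF/THF/H2O, 60 °C, final ca. 1 mM
Reagents that add atoms: none
Why: 9-BBN adds anti-Markovnikov to the monosubstituted C13–C14 alkene to give primary borane 20; zerovalent palladium, formed from Pd(dppf)Cl2, inserts into the ring A C–Br bond, the base-activated borate hands its primary alkyl group to divalent palladium, and reductive elimination makes the aryl–C14 bond. The closest known reaction type is the B-alkyl Suzuki–Miyaura macrocyclization of an alkyl-9-BBN with an aryl or alkenyl halide. The 22-membered ring closes end to end by intramolecular C(sp2)–C(sp3) reductive elimination from a large palladacycle, and slow addition to high dilution should favour this over oligomerization. No stereocenter is formed; C1 (R) and the E-alkene at C8–C9 are carried through unchanged. The step needs chemoselective hydroboration, secured by the large rate preference of the bulky 9-BBN for the terminal over the internal E-alkene. It also needs coupling faster than β-hydride elimination, secured by the wide-bite-angle dppf ligand, the AsPh3 co-ligand and the bromide carbon flanked only by ring CH.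

Step 14
Reactants: 21 (1R,8E)-1-O-TBS-tri-O-MOM derivative of the target
Product: 23 (1R,8E)-1-O-TBS derivative of the target (macrocyclic triphenol with C1 silyl ether), via tris(trimethylsilyl) aryl ether 22 (not isolated)
Conditions: TMSOTf, 2,2'-bipyridyl, CH2Cl2/CH3CN, 0 °C → rt; then H2O, rt
Reagents that add atoms: none
Why: Silyl triflate/2,2'-bipyridyl cleavage of aromatic MOM ethers; the buffered silyl triflate turns each ArO–CH2OMe into ArO–SiMe3 plus an N-(methoxymethyl)bipyridinium salt and water then hydrolyses the aryl TMS ethers, so no Brønsted acid reaches the benzylic C1–O bond, which stays as its TBS ether.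

Step 15
Reactants: 23 (1R,8E)-1-O-TBS derivative of the target
Product: 24 target
Conditions: TBAF, AcOH (buffer), THF, 0 °C → rt
Reagents that add atoms: none
Why: Fluoride-mediated desilylation of the secondary TBS ether under buffered, non-ionizing conditions should leave the R configuration at C1 and the E-alkene intact.

**Compound list**

1 | methyl gallate | COC(=O)c1cc(O)c(O)c(O)c1 | starting material
2 | methyl 4-(benzyloxy)-3,5-dihydroxybenzoate | COC(=O)c1cc(O)c(OCc2ccccc2)c(O)c1 | intermediate
3 | methyl 4-(benzyloxy)-3,5-bis(methoxymethoxy)benzoate | COC(=O)c1cc(OCOC)c(OCc2ccccc2)c(OCOC)c1 | intermediate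
4 | methyl 4-hydroxy-3,5-bis(methoxymethoxy)benzoate | COC(=O)c1cc(OCOC)c(O)c(OCOC)c1 | intermediate
5 | 3,5-dibromophenol | Oc1cc(Br)cc(Br)c1 | starting material
6 | 1,3-dibromo-5-(methoxymethoxy)benzene | COCOc1cc(Br)cc(Br)c1 | intermediate
7 | methyl 4-[3-bromo-5-(methoxymethoxy)phenoxy]-3,5-bis(methoxymethoxy)benzoate | COC(=O)c1cc(OCOC)c(Oc2cc(Br)cc(OCOC)c2)c(OCOC)c1 | intermediate
8 | 4-[3-bromo-5-(methoxymethoxy)phenoxy]-N-methoxy-N-methyl-3,5-bis(methoxymethoxy)benzamide | CON(C)C(=O)c1cc(OCOC)c(Oc2cc(Br)cc(OCOC)c2)c(OCOC)c1 | intermediate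
9 | oct-7-yn-1-ol | OCCCCCCC#C | starting material
10 | 5-bromopent-1-ene | BrCCCC=C | starting material
11 | dilithium alkoxide acetylide of oct-7-yn-1-ol | [Li]OCCCCCCC#C[Li] | intermediate
12 | tridec-12-en-7-yn-1-ol | OCCCCCCC#CCCCC=C | intermediate
13 | (E)-trideca-7,12-dien-1-ol | OCCCCCC/C=C/CCCC=C | intermediate
14 | (E)-13-bromotrideca-1,6-diene | BrCCCCCC/C=C/CCCC=C | intermediate
15 | (E)-trideca-7,12-dien-1-ylmagnesium bromide | Br[Mg]CCCCCC/C=C/CCCC=C | intermediate
16 | bromomagnesium alkoxide of the N-methoxy-N-methyl hemiaminal (tetrahedral chelate of 8 and 15) | COCOc1cc(Br)cc(c1)Oc1c(OCOC)cc(cc1OCOC)C(O[Mg]Br)(N(C)OC)CCCCCC/C=C/CCCC=C | intermediate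
17 | (E)-1-{4-[3-bromo-5-(methoxymethoxy)phenoxy]-3,5-bis(methoxymethoxy)phenyl}tetradeca-8,13-dien-1-one | COCOc1cc(Br)cc(c1)Oc1c(OCOC)cc(cc1OCOC)C(=O)CCCCCC/C=C/CCCC=C | intermediate
18 | (R,E)-1-{4-[3-bromo-5-(methoxymethoxy)phenoxy]-3,5-bis(methoxymethoxy)phenyl}tetradeca-8,13-dien-1-ol | COCOc1cc(Br)cc(c1)Oc1c(OCOC)cc(cc1OCOC)[C@H](O)CCCCCC/C=C/CCCC=C | intermediate
19 | TBS ether of 18 (macrocyclization precursor) | COCOc1cc(Br)cc(c1)Oc1c(OCOC)cc(cc1OCOC)[C@H](O[Si](C)(C)C(C)(C)C)CCCCCC/C=C/CCCC=C | intermediate
20 | C14 B-alkyl-9-borabicyclo[3.3.1]nonane adduct of 19 | COCOc1cc(Br)cc(c1)Oc1c(OCOC)cc(cc1OCOC)[C@H](O[Si](C)(C)C(C)(C)C)CCCCCC/C=C/CCCCCB1C2CCCC1CCC2 | intermediate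
21 | (1R,8E)-1-O-TBS-tri-O-MOM derivative of the target (22-membered ring: C1–C14, ring A bridged 1,3 with OMOM at the third meta position, ring B bridged 1,4 with OMOM on both carbons next to the ether carbon) | COCOc1cc2cc(c1)Oc1c(OCOC)cc(cc1OCOC)[C@H](O[Si](C)(C)C(C)(C)C)CCCCCC/C=C/CCCCC2 | intermediate
22 | tris(trimethylsilyl) aryl ether of 23 | C[Si](C)(C)Oc1cc2cc(c1)Oc1c(O[Si](C)(C)C)cc(cc1O[Si](C)(C)C)[C@H](O[Si](C)(C)C(C)(C)C)CCCCCC/C=C/CCCCC2 | intermediate
23 | (1R,8E)-1-O-TBS derivative of the target | Oc1cc2cc(c1)Oc1c(O)cc(cc1O)[C@H](O[Si](C)(C)C(C)(C)C)CCCCCC/C=C/CCCCC2 | intermediate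
24 | target | Oc1cc2cc(c1)Oc1c(O)cc(cc1O)[C@H](O)CCCCCC/C=C/CCCCC2 | target

**Step count**

Total: 15 steps. Longest linear sequence: 11 steps (1, 2, 3, 5, 6, 10, 11, 12, 13, 14, 15 from methyl gallate).

**Steps most likely to fail**

Step 13 (macrocyclization). Intermolecular coupling to oligomers may outrun ring closure, or slow transmetalation at high dilution may let protodeboronation and β-hydride elimination return open-chain material. The fallback closes the same aryl–C14 bond with zinc in place of boron; it sets out from 19 and comes back at 21. Hydroboration of 19 with 9-BBN (through 20) and oxidation with NaOH/H2O2 should give the primary alcohol (6E,14R)-14-aryl-14-(tert-butyldimethylsilyloxy)tetradec-6-en-1-ol F1. Treatment with I2, PPh3 and imidazole in CH2Cl2 should give the primary iodide F2. Activated zinc dust with LiCl in THF should insert into the C–I bond only, giving the alkylzinc iodide F3, which is not isolated. Slow addition of it to Pd(OAc)2/SPhos in THF/NMP at 50 °C (intramolecular Negishi coupling) should give 21.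

Step 5 (Ullmann coupling). The doubly ortho-substituted, ester-deactivated phenoxide may couple sluggishly, so that long heating brings ester hydrolysis or double arylation of the dibromide. The fallback turns ring A into the nucleophile-free partner of an oxidative coupling; it sets out from 6 (with 4) and comes back at 7. Mono bromine–lithium exchange of 6 (n-BuLi, THF/toluene, −78 °C), B(OiPr)3 and aqueous work-up should give (3-bromo-5-(methoxymethoxy)phenyl)boronic acid F4. Chan–Lam–Evans coupling of it with phenol 4 (Cu(OAc)2, pyridine, Et3N, 4 Å sieves, CH2Cl2, air, rt) should give 7 at room temperature, with the aryl bromide untouched.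

Step 14 (MOM removal). The silyl triflate may ionize or desilylate the benzylic C1–O bond (loss of configuration, elimination toward the styrene), or the two crowded MOM ethers flanking the diaryl ether may cleave incompletely. The fallback takes the carbinol out of play before acid is used; it sets out from 21 and comes back at 24. TBAF should give the macrocyclic carbinol tri-MOM ether F5, and Dess–Martin periodinane in CH2Cl2 the macrocyclic aryl ketone tri-MOM ether F6. With no ionizable benzylic C–O bond left, HCl in MeOH/THF at 40 °C should cleave all three MOM ethers to the macrocyclic triphenol ketone F7. Transfer hydrogenation with RuCl(p-cymene)[(R,R)-TsDPEN] in HCO2H/Et3N then re-sets C1 as R and gives 24.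

**Further compounds**

F1 | step 13 | (6E,14R)-14-{4-[3-bromo-5-(methoxymethoxy)phenoxy]-3,5-bis(methoxymethoxy)phenyl}-14-(tert-butyldimethylsilyloxy)tetradec-6-en-1-ol | COCOc1cc(Br)cc(c1)Oc1c(OCOC)cc(cc1OCOC)[C@H](O[Si](C)(C)C(C)(C)C)CCCCCC/C=C/CCCCCO
F2 | step 13 | primary iodide from F1 (C14 iodide) | COCOc1cc(Br)cc(c1)Oc1c(OCOC)cc(cc1OCOC)[C@H](O[Si](C)(C)C(C)(C)C)CCCCCC/C=C/CCCCCI
F3 | step 13 | alkylzinc iodide from F2 | COCOc1cc(Br)cc(c1)Oc1c(OCOC)cc(cc1OCOC)[C@H](O[Si](C)(C)C(C)(C)C)CCCCCC/C=C/CCCCC[Zn]I
F4 | step 5 | (3-bromo-5-(methoxymethoxy)phenyl)boronic acid | COCOc1cc(Br)cc(c1)B(O)O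
F5 | step 14 | (1R,8E)-tri-O-MOM derivative of the target (free C1 carbinol) | COCOc1cc2cc(c1)Oc1c(OCOC)cc(cc1OCOC)[C@H](O)CCCCCC/C=C/CCCCC2
F6 | step 14 | (8E)-1-oxo-tri-O-MOM macrocycle (aryl ketone) | COCOc1cc2cc(c1)Oc1c(OCOC)cc(cc1OCOC)C(=O)CCCCCC/C=C/CCCCC2
F7 | step 14 | (8E)-1-oxo macrocyclic triphenol | Oc1cc2cc(c1)Oc1c(O)cc(cc1O)C(=O)CCCCCC/C=C/CCCCC2
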